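The oxolane ring (O1, C2 bearing the benzyl group, C3 carbinol, C4, C5 bearing the aroylmethyl chain) is disconnected at O1–C5 and C2–C3. O1=C2 is then the carbonyl of an O-benzyl homovanillin, and C3–C4–C5 a latent 1,3-zwitterion stored in a racemic styryl-donor, malonyl-acceptor cyclopropane. A magnesium–pybox dynamic kinetic asymmetric (3+2) annulation unites them in one operation, exploiting the cis relation of the C2 and C5 substituents across the ring oxygen and setting both centres. The malonyl carbon C3 is afterwards degraded to the ketone and reduced from the open face to the all-cis carbinol; the styryl group is the masked aroylmethyl chain.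

Key step: step 4

Remark: the (S,S) antipode of the pybox ligand is assumed to deliver the (2R,5R) cycloadduct; if the sense of induction is the opposite, its mirror image is used.

Step 1
Reactants: 1 dimethyl 2-vinylcyclopropane-1,1-dicarboxylate (racemic); 2 4-benzyloxy-3-methoxystyrene
Product: 3 dimethyl 2-[(E)-2-(4-benzyloxy-3-methoxyphenyl)ethenyl]cyclopropane-1,1-dicarboxylate (racemic)
Conditions: second-generation Grubbs catalyst RuCl2(H2IMes)(PCy3)(=CHPh) (5 mol %), 2 (3 equiv), CH2Cl2, 40 °C
Reagents that add atoms: none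
Why: Olefin cross-metathesis between the monosubstituted vinyl group of 1 and the excess styrene 2 is driven by loss of ethene and should give the thermodynamically favoured (E)-styryl donor, with no stereocentre set because the key step consumes the racemate.

Step 2
Reactants: 4 2-(4-hydroxy-3-methoxyphenyl)ethanol (homovanillyl alcohol)
Product: 5 2-(4-benzyloxy-3-methoxyphenyl)ethanol
Conditions: BnBr, K2CO3, acetone, 56 °C
Reagents that add atoms: benzyl bromide, BrCc1ccccc1
Why: Williamson etherification, in which carbonate deprotonates only the phenol, so the phenoxide is benzylated while the primary alcohol stays free.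

Step 3
Reactants: 5 2-(4-benzyloxy-3-methoxyphenyl)ethanol
Product: 6 (4-benzyloxy-3-methoxyphenyl)acetaldehyde
Conditions: Dess–Martin periodinane, CH2Cl2, 0 → 23 °C
Reagents that add atoms: none
Why: Dess–Martin oxidation should stop cleanly at the enolisable arylacetaldehyde under non-basic conditions, and the aldehyde is used at once.

Step 4
Reactants: 3 dimethyl 2-[(E)-2-(4-benzyloxy-3-methoxyphenyl)ethenyl]cyclopropane-1,1-dicarboxylate (racemic); 6 (4-benzyloxy-3-methoxyphenyl)acetaldehyde
Product: 7 dimethyl (2R,5R)-2-(4-benzyloxy-3-methoxybenzyl)-5-[(E)-2-(4-benzyloxy-3-methoxyphenyl)ethenyl]oxolane-3,3-dicarboxylate (2,5-cis)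
Conditions: MgI2 (10 mol %), (S,S)-tBu-pybox (12 mol %), 6 (2 equiv), CCl4, 23 °C
Reagents that add atoms: none
Why: Chelation of the malonyl group of 3 by the chiral magnesium Lewis acid ionises the cyclopropane bond between the malonyl carbon and the styryl-bearing carbon (the future C3 and C5) to a configurationally labile, styryl-stabilised intimate ion pair, so the two antipodes of 3 interconvert while the catalyst lets one react faster. The carbonyl oxygen of 6 attacks the donor carbon with inversion (O1–C5 bond) and the magnesium malonate enolate then adds to the resulting oxocarbenium carbon (C2–C3 bond); the closest known reaction type is the Lewis acid-catalysed (3+2) annulation of donor–acceptor cyclopropanes with aldehydes in its dynamic kinetic asymmetric form. The oxolane ring closes by a 5-(enolexo)-endo-trig aldol-type attack on the (E)-oxocarbenium ion through an envelope transition state with the C2 and C5 substituents pseudo-equatorial. C5 is set by the pybox ligand, which selects the cyclopropane antipode, and C2 follows from C5 through the cis-selective ring closure. The step needs attack at the cyclopropane carbon and not at the styryl terminus, and it must outrun self-aldol of 6; the tight chelated ion pair and the excess of 6 should secure both.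

Step 5
Reactants: 7 dimethyl (2R,5R)-2-(4-benzyloxy-3-methoxybenzyl)-5-[(E)-2-(4-benzyloxy-3-methoxyphenyl)ethenyl]oxolane-3,3-dicarboxylate
Product: 8 (2R,5R)-2-(4-benzyloxy-3-methoxybenzyl)-5-[(E)-2-(4-benzyloxy-3-methoxyphenyl)ethenyl]oxolane-3,3-dicarboxylic acid
Conditions: KOH, MeOH/THF/H2O, 50 °C; then 1 M HCl to pH 3, 0 °C
Reagents that add atoms: potassium hydroxide, [K+].[OH-]
Why: Saponification (BAc2) of both methyl esters is safe because the quaternary malonate can neither enolise nor eliminate, and cold, brief acidification spares the acid-sensitive cinnamyl-type C5–O1 bond and avoids thermal decarboxylation.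

Step 6
Reactants: 8 (2R,5R)-2-(4-benzyloxy-3-methoxybenzyl)-5-[(E)-2-(4-benzyloxy-3-methoxyphenyl)ethenyl]oxolane-3,3-dicarboxylic acid
Product: 11 (2R,5R)-2-(4-benzyloxy-3-methoxybenzyl)-5-[(E)-2-(4-benzyloxy-3-methoxyphenyl)ethenyl]oxolan-3-one, via bis(acyl azide) 9 (not isolated), via geminal diisocyanate 10 (not isolated)
Conditions: (PhO)2P(O)N3, Et3N, PhMe, 0 → 23 °C; then 85 °C; then AcOH/H2O/THF, 40 °C
Reagents that add atoms: water, O; diphenylphosphoryl azide, [N-]=[N+]=NP(=O)(Oc1ccccc1)Oc1ccccc1 (its nitrogen atoms appear in 9 and 10 only)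
Why: Double Curtius rearrangement of a disubstituted malonic acid (acyl azide formation, thermal loss of N2 to the geminal diisocyanate, hydrolysis of the geminal diamine) is the classical malonic acid to ketone degradation and needs only weak acid, so the styrene, the cinnamyl-type ether and the C2 centre next to the new ketone should survive.

Step 7
Reactants: 11 (2R,5R)-2-(4-benzyloxy-3-methoxybenzyl)-5-[(E)-2-(4-benzyloxy-3-methoxyphenyl)ethenyl]oxolan-3-one
Product: 12 (2R,3R,5R)-2-(4-benzyloxy-3-methoxybenzyl)-5-[(E)-2-(4-benzyloxy-3-methoxyphenyl)ethenyl]oxolan-3-ol (all-cis)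
Conditions: LiBH(s-Bu)3 (L-Selectride), THF, −78 °C; then H2O
Reagents that add atoms: none
Why: Substrate-controlled ketone reduction, in which the bulky hydride attacks C3 from the face opposite the cis C2 and C5 substituents and so places the hydroxyl cis to both (3R), at a temperature where enolisation towards C2 does not compete.

Step 8
Reactants: 12 (2R,3R,5R)-2-(4-benzyloxy-3-methoxybenzyl)-5-[(E)-2-(4-benzyloxy-3-methoxyphenyl)ethenyl]oxolan-3-ol
Product: 13 (2R,3R,5R)-2-(4-benzyloxy-3-methoxybenzyl)-5-[2-(4-benzyloxy-3-methoxyphenyl)-2-oxoethyl]oxolan-3-ol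
Conditions: FeCl2 (10 mol %), neocuproine (10 mol %), PhSiH3, air (1 atm), EtOH, 50 °C
Reagents that add atoms: dioxygen, O=O
Why: Iron hydride hydrogen-atom-transfer Wacker-type oxidation (Mukaiyama manifold), in which the hydrogen atom adds to the alkene carbon next to C5 to give the benzylic radical that is trapped by O2 and collapses to the aryl ketone, so the carbonyl should appear only at the benzylic carbon and the free C3 hydroxyl cannot take part in a nucleometalation.

Step 9
Reactants: 13 (2R,3R,5R)-2-(4-benzyloxy-3-methoxybenzyl)-5-[2-(4-benzyloxy-3-methoxyphenyl)-2-oxoethyl]oxolan-3-ol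
Product: 14 Renealtin A, (2R,3R,5R)-2-(4-hydroxy-3-methoxybenzyl)-5-[2-(4-hydroxy-3-methoxyphenyl)-2-oxoethyl]oxolan-3-ol
Conditions: H2 (1 atm), 10 % Pd/C, EtOAc, 23 °C
Reagents that add atoms: none
Why: Hydrogenolysis of the two aryl benzyl ethers under neutral conditions should leave the base-sensitive β-alkoxy ketone and its C5 centre untouched, the electron-rich aryl ketone being reduced far more slowly.

Compound list
1 | dimethyl 2-vinylcyclopropane-1,1-dicarboxylate (racemic) | C=CC1CC1(C(=O)OC)C(=O)OC | starting material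
2 | 4-benzyloxy-3-methoxystyrene | C=Cc1ccc(OCc2ccccc2)c(OC)c1 | starting material
3 | dimethyl 2-[(E)-2-(4-benzyloxy-3-methoxyphenyl)ethenyl]cyclopropane-1,1-dicarboxylate (racemic) | COC(=O)C1(C(=O)OC)CC1/C=C/c1ccc(OCc2ccccc2)c(OC)c1 | intermediate
4 | 2-(4-hydroxy-3-methoxyphenyl)ethanol (homovanillyl alcohol) | COc1cc(CCO)ccc1O | starting material
5 | 2-(4-benzyloxy-3-methoxyphenyl)ethanol | COc1cc(CCO)ccc1OCc1ccccc1 | intermediate
6 | (4-benzyloxy-3-methoxyphenyl)acetaldehyde | COc1cc(CC=O)ccc1OCc1ccccc1 | intermediate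
7 | dimethyl (2R,5R)-2-(4-benzyloxy-3-methoxybenzyl)-5-[(E)-2-(4-benzyloxy-3-methoxyphenyl)ethenyl]oxolane-3,3-dicarboxylate | COc1cc(C[C@H]2O[C@@H](/C=C/c3ccc(OCc4ccccc4)c(OC)c3)CC2(C(=O)OC)C(=O)OC)ccc1OCc1ccccc1 | intermediate
8 | (2R,5R)-2-(4-benzyloxy-3-methoxybenzyl)-5-[(E)-2-(4-benzyloxy-3-methoxyphenyl)ethenyl]oxolane-3,3-dicarboxylic acid | COc1cc(C[C@H]2O[C@@H](/C=C/c3ccc(OCc4ccccc4)c(OC)c3)CC2(C(=O)O)C(=O)O)ccc1OCc1ccccc1 | intermediate
9 | (2R,5R)-2-(4-benzyloxy-3-methoxybenzyl)-5-[(E)-2-(4-benzyloxy-3-methoxyphenyl)ethenyl]oxolane-3,3-dicarbonyl diazide | COc1cc(C[C@H]2O[C@@H](/C=C/c3ccc(OCc4ccccc4)c(OC)c3)CC2(C(=O)N=[N+]=[N-])C(=O)N=[N+]=[N-])ccc1OCc1ccccc1 | intermediate (not isolated)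
10 | (2R,5R)-2-(4-benzyloxy-3-methoxybenzyl)-5-[(E)-2-(4-benzyloxy-3-methoxyphenyl)ethenyl]-3,3-diisocyanatooxolane | COc1cc(C[C@H]2O[C@@H](/C=C/c3ccc(OCc4ccccc4)c(OC)c3)CC2(N=C=O)N=C=O)ccc1OCc1ccccc1 | intermediate (not isolated)
11 | (2R,5R)-2-(4-benzyloxy-3-methoxybenzyl)-5-[(E)-2-(4-benzyloxy-3-methoxyphenyl)ethenyl]oxolan-3-one | COc1cc(C[C@H]2O[C@@H](/C=C/c3ccc(OCc4ccccc4)c(OC)c3)CC2=O)ccc1OCc1ccccc1 | intermediate
12 | (2R,3R,5R)-2-(4-benzyloxy-3-methoxybenzyl)-5-[(E)-2-(4-benzyloxy-3-methoxyphenyl)ethenyl]oxolan-3-ol | COc1cc(C[C@H]2O[C@@H](/C=C/c3ccc(OCc4ccccc4)c(OC)c3)C[C@H]2O)ccc1OCc1ccccc1 | intermediate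
13 | (2R,3R,5R)-2-(4-benzyloxy-3-methoxybenzyl)-5-[2-(4-benzyloxy-3-methoxyphenyl)-2-oxoethyl]oxolan-3-ol | COc1cc(C[C@H]2O[C@@H](CC(=O)c3ccc(OCc4ccccc4)c(OC)c3)C[C@H]2O)ccc1OCc1ccccc1 | intermediate
14 | Renealtin A, (2R,3R,5R)-2-(4-hydroxy-3-methoxybenzyl)-5-[2-(4-hydroxy-3-methoxyphenyl)-2-oxoethyl]oxolan-3-ol | COc1cc(C[C@H]2O[C@@H](CC(=O)c3ccc(O)c(OC)c3)C[C@H]2O)ccc1O | target

Total step count: 9
Longest linear sequence: 8 steps (4 → 5 → 6 → 7 → 8 → 11 → 12 → 13 → 14, steps 2 to 9); step 1 is the convergent branch.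

Steps most likely to fail

Step 4. The enolisable aldehyde 6 may self-condense at the Lewis acid faster than it is captured, and the catalyst may discriminate the equilibrating cyclopropane antipodes incompletely. Ionisation of the product at C5 by the Lewis acid may also erode the cis relation. Fallback: setting out from 3 and 6, the same two ring bonds would be made in one operation by the racemic annulation under Sn(OTf)2 (5 mol %, CH2Cl2, 23 °C), a well-precedented and likewise cis-selective variant, to give the racemic cis-cycloadduct F1. Saponification as in step 5 would give the racemic diacid F2. Classical resolution by fractional crystallisation with the required enantiomer of 1-phenylethylamine would give the bis(1-phenylethylammonium) salt F3 of the (2R,5R)-acid, and cold acidification of this salt comes back to the route at 8.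

Step 6. A half-rearranged isocyanato acid may cyclise on itself, or amine and isocyanate may combine to ureas during hydrolysis, so that the two carboxyl carbons are not fully excised. Fallback: setting out from 8, heating in pyridine (100 °C) would remove one carboxyl to give the oxolane-3-carboxylic acid F4 as C3 epimers. Its dianion (LDA, 2.2 equiv, THF, −78 °C) would be oxygenated with O2 to the α-hydroperoxy acid F5, which on acidification (TsOH, 0 °C) loses CO2 and water and comes back to the route at 11.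

Step 8. Hydrogen-atom transfer to the 1,2-disubstituted styrene may be sluggish, and the benzylic peroxide may be over-reduced to the alcohol instead of collapsing to the ketone. Fallback: setting out from 12, ionic Markovnikov hydration by oxymercuration (Hg(OAc)2, THF/H2O, 23 °C) would place the hydroxyl at the benzylic carbon to give the organomercurial F6. This would be reduced in the same flask (NaBH4, aq. NaOH) to the benzylic alcohol F7; MnO2 (CH2Cl2, 23 °C), which oxidises only the benzylic carbinol, then comes back to the route at 13.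

Further compounds
F1 | step 4 | racemic cis-cycloadduct, dimethyl (2R*,5R*)-2-(4-benzyloxy-3-methoxybenzyl)-5-[(E)-2-(4-benzyloxy-3-methoxyphenyl)ethenyl]oxolane-3,3-dicarboxylate (both antipodes written) | COc1cc(C[C@H]2O[C@@H](/C=C/c3ccc(OCc4ccccc4)c(OC)c3)CC2(C(=O)OC)C(=O)OC)ccc1OCc1ccccc1.COc1cc(C[C@@H]2O[C@H](/C=C/c3ccc(OCc4ccccc4)c(OC)c3)CC2(C(=O)OC)C(=O)OC)ccc1OCc1ccccc1
F2 | step 4 | racemic cis-diacid, (2R*,5R*)-2-(4-benzyloxy-3-methoxybenzyl)-5-[(E)-2-(4-benzyloxy-3-methoxyphenyl)ethenyl]oxolane-3,3-dicarboxylic acid (both antipodes written) | COc1cc(C[C@H]2O[C@@H](/C=C/c3ccc(OCc4ccccc4)c(OC)c3)CC2(C(=O)O)C(=O)O)ccc1OCc1ccccc1.COc1cc(C[C@@H]2O[C@H](/C=C/c3ccc(OCc4ccccc4)c(OC)c3)CC2(C(=O)O)C(=O)O)ccc1OCc1ccccc1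
F3 | step 4 | bis(1-phenylethylammonium) salt of the (2R,5R)-diacid (the structure does not show the hand of the amine) | COc1cc(C[C@H]2O[C@@H](/C=C/c3ccc(OCc4ccccc4)c(OC)c3)CC2(C(=O)[O-])C(=O)[O-])ccc1OCc1ccccc1.CC([NH3+])c1ccccc1.CC([NH3+])c1ccccc1
F4 | step 6 | (2R,5R)-2-(4-benzyloxy-3-methoxybenzyl)-5-[(E)-2-(4-benzyloxy-3-methoxyphenyl)ethenyl]oxolane-3-carboxylic acid (C3 epimers) | COc1cc(C[C@H]2O[C@@H](/C=C/c3ccc(OCc4ccccc4)c(OC)c3)CC2C(=O)O)ccc1OCc1ccccc1
F5 | step 6 | (2R,5R)-2-(4-benzyloxy-3-methoxybenzyl)-5-[(E)-2-(4-benzyloxy-3-methoxyphenyl)ethenyl]-3-hydroperoxyoxolane-3-carboxylic acid (C3 epimers, not isolated) | COc1cc(C[C@H]2O[C@@H](/C=C/c3ccc(OCc4ccccc4)c(OC)c3)CC2(OO)C(=O)O)ccc1OCc1ccccc1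
F6 | step 8 | organomercurial with acetoxymercurio at the carbon next to C5 and hydroxyl at the benzylic carbon (not isolated) | COc1cc(C[C@H]2O[C@@H](C([Hg]OC(C)=O)C(O)c3ccc(OCc4ccccc4)c(OC)c3)C[C@H]2O)ccc1OCc1ccccc1
F7 | step 8 | (2R,3R,5S)-2-(4-benzyloxy-3-methoxybenzyl)-5-[2-(4-benzyloxy-3-methoxyphenyl)-2-hydroxyethyl]oxolan-3-ol (epimers at the new carbinol) | COc1cc(C[C@H]2O[C@@H](CC(O)c3ccc(OCc4ccccc4)c(OC)c3)C[C@H]2O)ccc1OCc1ccccc1
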